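**Retrosynthetic overview**
1. Feature: the cyclohexene is numbered C1(CH3)=C2H–C3H(benzofuran-5-yl)–C4H(aroyl)–C5H(2,4-dihydroxyphenyl)–C6H2. The aryl groups on C3 and C5 are cis, the C4 aroyl group is trans to both, and each aryl carries an OH ortho to its ring bond (benzofuran O6, phenyl O2). These two oxygens are tied by O–Si(iPr)2–O–Si(iPr)2–O.
2. Key disconnection: C4–C5 and C2–C3. The benzofuranyl enone C3=C4 adds intramolecularly (Diels–Alder) to the 1-aryl-3-methyl-4-boryl diene C5=C6–C1=C2 in the aryl-endo/acyl-exo mode, under a chiral boron chelate on the 2-hydroxyaryl ketone.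
3. The adduct has the C1=C6 alkene and an allylboronate at C2. Fluoride-induced γ-protonation at C6 moves the alkene to C1=C2 and also cuts the tether, and MOM removal ends the route.
4. Precursor: a Claisen–Schmidt enone (prenylated resacetophenone plus 6-oxygenated 2-arylbenzofuran-5-carbaldehyde), a dienyl boronate (HWE enyne, then Cu methylboration) and the dichlorodisiloxane.
5. Ring order: benzofuran (Sonogashira/5-endo-dig), then the cyclohexene together with the temporary twelve-membered ring (key step), then opening of the twelve-membered ring.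

Key step: step 17

Assumption: the sense of induction of the VANOL–boron chelate is not established for an enone whose new α-bond goes to C5. The two VANOL antipodes are equally available, and the one that gives the (2S,3R,4S,5S) cycloadduct is assigned by a first run.

**Route**

Step 1
Reactants: 1 2',4'-dihydroxyacetophenone
Product: 2 1-[2,4-dihydroxy-3-(3-methylbut-2-en-1-yl)phenyl]ethanone
Conditions: prenyl bromide (1.0 equiv), KOH (aq), 0 °C → rt; chromatography
Reagents that add atoms: prenyl bromide, CC(C)=CCBr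
Why: Phenolate C-alkylation: in aqueous KOH the carbon between the two phenolate oxygens (C3) is the most nucleophilic ring position, so the 3-prenyl ketone should be the main C-alkylation product and is separated from the 5-prenyl and O-prenyl isomers.

Step 2
Reactants: 2 1-[2,4-dihydroxy-3-(3-methylbut-2-en-1-yl)phenyl]ethanone
Product: 3 1-[2-hydroxy-4-(methoxymethoxy)-3-(3-methylbut-2-en-1-yl)phenyl]ethanone
Conditions: MOMCl (1.1 equiv), K2CO3, acetone, 0 °C → rt
Reagents that add atoms: chloromethyl methyl ether, COCCl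
Why: Williamson-type O-alkylation: the 2-OH is hydrogen-bonded to the ketone and flanked by the prenyl group, so only the 4-OH is alkylated.

Step 3
Reactants: 4 3,5-dihydroxybenzaldehyde
Product: 5 3,5-bis(methoxymethoxy)benzaldehyde
Conditions: MOMCl (2.5 equiv), K2CO3, DMF, 0 °C → rt
Reagents that add atoms: chloromethyl methyl ether, COCCl
Why: Williamson-type O-alkylation of both unhindered phenols gives base-stable acetals that survive every later basic and organometallic step.

Step 4
Reactants: 5 3,5-bis(methoxymethoxy)benzaldehyde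
Product: 6 1-ethynyl-3,5-bis(methoxymethoxy)benzene
Conditions: Ohira–Bestmann reagent, K2CO3, MeOH, rt
Reagents that add atoms: dimethyl (1-diazo-2-oxopropyl)phosphonate, CC(=O)C(=[N+]=[N-])P(=O)(OC)OC
Why: Ohira–Bestmann (Seyferth–Gilbert) homologation works well on non-enolisable aromatic aldehydes, and MOM ethers are inert to K2CO3/MeOH.

Step 5
Reactants: 7 2,4-dihydroxybenzaldehyde
Product: 8 2,4-dihydroxy-5-iodobenzaldehyde
Conditions: ICl, AcOH, rt
Reagents that add atoms: iodine monochloride, ClI
Why: Electrophilic aromatic iodination: C5 is ortho to the 4-OH, para to the 2-OH and unhindered, so it is attacked in preference to the crowded C3 between the two hydroxyls.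

Step 6
Reactants: 8 2,4-dihydroxy-5-iodobenzaldehyde; 6 1-ethynyl-3,5-bis(methoxymethoxy)benzene
Product: 10 2-[3,5-bis(methoxymethoxy)phenyl]-6-hydroxy-1-benzofuran-5-carbaldehyde, via 5-{[3,5-bis(methoxymethoxy)phenyl]ethynyl}-2,4-dihydroxybenzaldehyde 9 (not isolated)
Conditions: PdCl2(PPh3)2 (3 mol %), CuI (5 mol %), Et3N, DMF, rt → 65 °C
Reagents that add atoms: none
Why: Sonogashira coupling followed in the same pot by Pd/Cu-promoted 5-endo-dig heteroannulation: only the 4-OH is ortho to the new alkyne, so it closes the furan ring while the aldehyde-chelated 2-OH remains as O6–H of the benzofuran.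

Step 7
Reactants: 10 2-[3,5-bis(methoxymethoxy)phenyl]-6-hydroxy-1-benzofuran-5-carbaldehyde
Product: 11 6-(allyloxy)-2-[3,5-bis(methoxymethoxy)phenyl]-1-benzofuran-5-carbaldehyde
Conditions: allyl bromide, K2CO3, DMF, 50 °C
Reagents that add atoms: allyl bromide, C=CCBr
Why: Williamson etherification masks the phenol, which as a phenoxide would deactivate the aldehyde in the aldol step, with a group that is base-stable and orthogonal to MOM.

Step 8
Reactants: 11 6-(allyloxy)-2-[3,5-bis(methoxymethoxy)phenyl]-1-benzofuran-5-carbaldehyde; 3 1-[2-hydroxy-4-(methoxymethoxy)-3-(3-methylbut-2-en-1-yl)phenyl]ethanone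
Product: 12 (E)-3-{6-(allyloxy)-2-[3,5-bis(methoxymethoxy)phenyl]-1-benzofuran-5-yl}-1-[2-hydroxy-4-(methoxymethoxy)-3-(3-methylbut-2-en-1-yl)phenyl]prop-2-en-1-one
Conditions: KOH, EtOH/THF, rt
Reagents that add atoms: none
Why: Claisen–Schmidt condensation as used for 2'-hydroxychalcones: E1cB dehydration gives the (E)-C3=C4 enone, and MOM, allyl and prenyl groups are stable to KOH.

Step 9
Reactants: 12 allyl-protected enone
Product: 13 (E)-3-{2-[3,5-bis(methoxymethoxy)phenyl]-6-hydroxy-1-benzofuran-5-yl}-1-[2-hydroxy-4-(methoxymethoxy)-3-(3-methylbut-2-en-1-yl)phenyl]prop-2-en-1-one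
Conditions: Pd(PPh3)4 (5 mol %), morpholine, THF, rt, dark
Reagents that add atoms: none
Why: Tsuji–Trost-type Pd(0) deallylation: only the aryl allyl ether ionises to a π-allyl complex, which morpholine traps, while the C-prenyl group, MOM ethers and enone are untouched.

Step 10
Reactants: 7 2,4-dihydroxybenzaldehyde
Product: 14 2-hydroxy-4-(methoxymethoxy)benzaldehyde
Conditions: MOMCl (1.05 equiv), K2CO3, acetone, 0 °C → rt
Reagents that add atoms: chloromethyl methyl ether, COCCl
Why: Selective Williamson-type O-alkylation: the 2-OH is held in a hydrogen bond to the aldehyde, so the more acidic and accessible 4-OH reacts.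

Step 11
Reactants: 14 2-hydroxy-4-(methoxymethoxy)benzaldehyde
Product: 15 4-(methoxymethoxy)-2-[(triisopropylsilyl)oxy]benzaldehyde
Conditions: TIPSCl, imidazole, DMF, rt
Reagents that add atoms: chlorotriisopropylsilane, CC(C)[Si](Cl)(C(C)C)C(C)C
Why: Imidazole-promoted phenol silylation: the hindered TIPS ether is chosen because it should survive LiHMDS, K2CO3/MeOH and NaOtBu and still leave with fluoride in the presence of MOM and Bpin.

Step 12
Reactants: 15 4-(methoxymethoxy)-2-[(triisopropylsilyl)oxy]benzaldehyde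
Product: 16 (E)-{4-[4-(methoxymethoxy)-2-(triisopropylsilyloxy)phenyl]but-3-en-1-yn-1-yl}trimethylsilane
Conditions: (EtO)2P(O)CH2C≡CSiMe3, LiHMDS, THF, −78 °C → rt
Reagents that add atoms: diethyl [3-(trimethylsilyl)prop-2-yn-1-yl]phosphonate, CCOP(=O)(CC#C[Si](C)(C)C)OCC
Why: Horner–Wadsworth–Emmons olefination: the stabilised propargylic phosphonate anion adds reversibly to the aromatic aldehyde and should give the (E)-enyne, which fixes the C5=C6 geometry.

Step 13
Reactants: 16 (E)-TMS-enyne
Product: 17 (E)-[2-(but-1-en-3-yn-1-yl)-5-(methoxymethoxy)phenoxy]triisopropylsilane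
Conditions: K2CO3 (cat.), MeOH/THF, 0 °C
Reagents that add atoms: none
Why: Methoxide-induced protiodesilylation of the alkynylsilane is much faster than attack on the hindered aryl O–TIPS bond.

Step 14
Reactants: 17 terminal (E)-enyne
Product: 18 2-{(1E,3E)-4-[4-(methoxymethoxy)-2-(triisopropylsilyloxy)phenyl]-2-methylbuta-1,3-dien-1-yl}-4,4,5,5-tetramethyl-1,3,2-dioxaborolane
Conditions: CuCl (10 mol %), Xantphos (10 mol %), NaOtBu, B2pin2 (1.1 equiv), MeI, THF, rt
Reagents that add atoms: bis(pinacolato)diboron, CC1(C)OB(OC1(C)C)B1OC(C)(C)C(C)(C)O1; iodomethane, CI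
Why: Copper-catalysed carboboration (methylboration) of a terminal alkyne: syn-borylcupration places boron on the terminal carbon (C2) and copper on the internal carbon (C1), and methylation of the alkenylcopper with retention leaves B and CH3 cis, which is the (E)-C1=C2 bond with boron in the outside position.

Step 15
Reactants: 18 TIPS-protected (E,E)-dienyl boronate
Product: 19 5-(methoxymethoxy)-2-[(1E,3E)-3-methyl-4-(4,4,5,5-tetramethyl-1,3,2-dioxaborolan-2-yl)buta-1,3-dien-1-yl]phenol
Conditions: TBAF (1.05 equiv), AcOH (1.1 equiv), THF, −20 → 0 °C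
Reagents that add atoms: none
Why: Buffered fluoride desilylation: aryl silyl ethers are cleaved within minutes at low temperature, so one equivalent of buffered fluoride should leave the alkenyl Bpin, the diene and the MOM ether intact.

Step 16
Reactants: 19 dienyl boronate phenol; 20 1,3-dichloro-1,1,3,3-tetraisopropyldisiloxane; 13 enone phenol
Product: 22 disiloxane-tethered (E)-enone/(E,E)-boryl diene (benzofuran O6–Si(iPr)2–O–Si(iPr)2–O2 of the dienyl arene; 2'-OH free), via 3-chloro-1,1,3,3-tetraisopropyldisiloxan-1-yl ether of the dienyl boronate phenol 21 (not isolated)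
Conditions: 19, 20 (4 equiv), imidazole, CH2Cl2, 0 °C; pentane, filtration under Ar, excess 20 distilled off (0.05 mbar, 60 °C); then 13, imidazole, DMAP (cat.), CH2Cl2, rt, dark
Reagents that add atoms: none
Why: Stepwise silyl ether formation (temporary silicon connection): the single phenol of 19 takes one Si–Cl of excess 20, the surplus dichloride is removed, and the remaining hindered Si–Cl then silylates only O6–H of 13 because the 2'-OH is hydrogen-bonded to the ketone and flanked by the prenyl group.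

Step 17
Reactants: 22 disiloxane-tethered enone/boryl diene
Product: 25 (2S,3R,4S,5S)-configured tethered exo cycloadduct with the C1=C6 alkene and Bpin on C2, via VANOL spiroborate chelate of the tethered precursor 23 (not isolated), via VANOL spiroborate chelate of the cycloadduct 24 (not isolated)
Conditions: VANOL, BH3·THF, AcOH (1.2 equiv each; the VANOL antipode that furnishes the 2S,3R,4S,5S cycloadduct), THF, rt, volatiles removed in vacuo; 22 (2 mM), 5 Å MS, PhCF3, rt → 40 °C, dark; then pH 7 buffer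
Reagents that add atoms: VANOL [3,3'-diphenyl-2,2'-binaphthalene-1,1'-diol], Oc1c(-c2c(O)c3ccccc3cc2-c2ccccc2)c(-c2ccccc2)cc2ccccc12; borane–tetrahydrofuran complex, [BH3-][O+]1CCCC1
Why: Proposed new method: the VANOL–boron fragment, made from VANOL, BH3·THF and AcOH and carried only by 23 and 24 until the buffer work-up releases it, binds the 2-hydroxyaryl ketone of 22 as a spiroborate chelate, which lowers the enone LUMO, and a concerted asynchronous normal-demand [4+2] cycloaddition of C3=C4 to the s-cis diene C5=C6–C1=C2 then forms C4–C5 and C2–C3. The closest known reaction types are the chiral-boron-promoted Diels–Alder reaction of 2'-hydroxychalcones with 1-aryl-3-methylbutadienes, the silicon-tethered intramolecular Diels–Alder reaction and the cycloaddition of 1-boryl dienes to cyclic allylboronates, and what is new is their combination in a tether that joins the diene terminus C5 to the distal enone carbon C3. The cyclohexene closes by the [4+2] ring closure itself, and the twelve-membered ring (C3, C4, C5, the two ortho-phenylene C–C pairs and O–Si–O–Si–O) closes with it as the long bridge of a bicyclo[9.3.1] frame. C3/C4 trans follows from the (E)-enone and C2/C5 cis from the (E,E)-diene by suprafacial addition, C4/C5 trans and C3/C5 cis follow from the aryl-endo/acyl-exo folding (so that C2–B, C3–aryl and C5–aryl share one face and the C4 aroyl group takes the other), and the absolute sense follows from the ligand, which shields one face of the chelated enone. The step needs acyl-exo selectivity, for which two elements work together: the cis-1,3 bridge leaves the three ring substituents pseudo-equatorial whereas acyl-endo folding would give a trans-1,3 (in,out) bridge with a pseudo-axial aryl, and the bulky spiroborate cannot sit under C6 and the C1 methyl group. It also needs C4–C5 rather than C3–C5 bonding, secured by the match of the largest diene HOMO coefficient at C2 (remote from the donor aryl) with the enone β-carbon C3, and ring closure rather than oligomerisation, secured by high dilution.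

Step 18
Reactants: 25 tethered exo cycloadduct
Product: 26 (3R,4R,5S)-4-[2-hydroxy-4-(methoxymethoxy)-3-prenylbenzoyl]-5-[2-hydroxy-4-(methoxymethoxy)phenyl]-3-{2-[3,5-bis(methoxymethoxy)phenyl]-6-hydroxy-1-benzofuran-5-yl}-1-methylcyclohex-1-ene
Conditions: TBAF·3H2O (8 equiv), THF, rt → 45 °C; aq NH4Cl
Reagents that add atoms: none
Why: Fluoride-mediated protodeboronation of an allylic pinacol boronate (SE2'): the fluoride (or neighbouring O6-phenoxide) boron ate complex is protonated by water at the γ-carbon C6, which moves the alkene to C1=C2 and erases the auxiliary C2 centre, while the same reagent cleaves both aryl O–Si bonds and cannot scramble C4 because the trans,trans arrangement is the more stable one.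

Step 19
Reactants: 26 tetrakis-MOM ether
Product: 27 CNP0150120.1, (3R,4R,5S)-4-(2,4-dihydroxy-3-prenylbenzoyl)-5-(2,4-dihydroxyphenyl)-3-[2-(3,5-dihydroxyphenyl)-6-hydroxy-1-benzofuran-5-yl]-1-methylcyclohex-1-ene
Conditions: HCl (1.25 M in MeOH), MeOH/THF, rt → 35 °C, Ar, stopped at full conversion
Reagents that add atoms: none
Why: Acid-catalysed acetal exchange (MOM methanolysis): aryl MOM ethers are cleaved by dilute methanolic HCl under conditions that prenylated 2'-hydroxyaryl ketones tolerate, no stereocentre is touched, and the mild acid and short contact time keep the prenyl and C1=C2 alkenes from adding the neighbouring phenols.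

**Compound list**
1 | 2',4'-dihydroxyacetophenone | CC(=O)c1ccc(O)cc1O | starting material
2 | 1-[2,4-dihydroxy-3-(3-methylbut-2-en-1-yl)phenyl]ethanone | CC(=O)c1ccc(O)c(CC=C(C)C)c1O | intermediate
3 | 1-[2-hydroxy-4-(methoxymethoxy)-3-(3-methylbut-2-en-1-yl)phenyl]ethanone | CC(=O)c1ccc(OCOC)c(CC=C(C)C)c1O | intermediate
4 | 3,5-dihydroxybenzaldehyde | O=Cc1cc(O)cc(O)c1 | starting material
5 | 3,5-bis(methoxymethoxy)benzaldehyde | O=Cc1cc(OCOC)cc(OCOC)c1 | intermediate
6 | 1-ethynyl-3,5-bis(methoxymethoxy)benzene | C#Cc1cc(OCOC)cc(OCOC)c1 | intermediate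
7 | 2,4-dihydroxybenzaldehyde | O=Cc1ccc(O)cc1O | starting material
8 | 2,4-dihydroxy-5-iodobenzaldehyde | O=Cc1cc(I)c(O)cc1O | intermediate
9 | 5-{[3,5-bis(methoxymethoxy)phenyl]ethynyl}-2,4-dihydroxybenzaldehyde | O=Cc1cc(C#Cc2cc(OCOC)cc(OCOC)c2)c(O)cc1O | intermediate
10 | 2-[3,5-bis(methoxymethoxy)phenyl]-6-hydroxy-1-benzofuran-5-carbaldehyde | O=Cc1cc2cc(-c3cc(OCOC)cc(OCOC)c3)oc2cc1O | intermediate
11 | 6-(allyloxy)-2-[3,5-bis(methoxymethoxy)phenyl]-1-benzofuran-5-carbaldehyde | O=Cc1cc2cc(-c3cc(OCOC)cc(OCOC)c3)oc2cc1OCC=C | intermediate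
12 | allyl-protected (E)-benzofuranyl enone | CC(C)=CCc1c(OCOC)ccc(C(=O)/C=C/c2cc3cc(-c4cc(OCOC)cc(OCOC)c4)oc3cc2OCC=C)c1O | intermediate
13 | (E)-benzofuranyl enone with free O6–H and 2'-OH | CC(C)=CCc1c(OCOC)ccc(C(=O)/C=C/c2cc3cc(-c4cc(OCOC)cc(OCOC)c4)oc3cc2O)c1O | intermediate
14 | 2-hydroxy-4-(methoxymethoxy)benzaldehyde | O=Cc1ccc(OCOC)cc1O | intermediate
15 | 4-(methoxymethoxy)-2-[(triisopropylsilyl)oxy]benzaldehyde | O=Cc1ccc(OCOC)cc1O[Si](C(C)C)(C(C)C)C(C)C | intermediate
16 | (E)-{4-[4-(methoxymethoxy)-2-(triisopropylsilyloxy)phenyl]but-3-en-1-yn-1-yl}trimethylsilane | C[Si](C)(C)C#C/C=C/c1ccc(OCOC)cc1O[Si](C(C)C)(C(C)C)C(C)C | intermediate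
17 | (E)-[2-(but-1-en-3-yn-1-yl)-5-(methoxymethoxy)phenoxy]triisopropylsilane | C#C/C=C/c1ccc(OCOC)cc1O[Si](C(C)C)(C(C)C)C(C)C | intermediate
18 | TIPS-protected (1E,3E)-1-aryl-3-methyl-4-(pinacolboryl)butadiene | COCOc1ccc(/C=C/C(C)=C/B2OC(C)(C)C(C)(C)O2)c(O[Si](C(C)C)(C(C)C)C(C)C)c1 | intermediate
19 | 5-(methoxymethoxy)-2-[(1E,3E)-3-methyl-4-(pinacolboryl)buta-1,3-dien-1-yl]phenol | COCOc1ccc(/C=C/C(C)=C/B2OC(C)(C)C(C)(C)O2)c(O)c1 | intermediate
20 | 1,3-dichloro-1,1,3,3-tetraisopropyldisiloxane | CC(C)[Si](Cl)(C(C)C)O[Si](Cl)(C(C)C)C(C)C | starting material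
21 | 3-chloro-1,1,3,3-tetraisopropyldisiloxan-1-yl ether of the dienyl boronate phenol | COCOc1ccc(/C=C/C(C)=C/B2OC(C)(C)C(C)(C)O2)c(O[Si](C(C)C)(C(C)C)O[Si](Cl)(C(C)C)C(C)C)c1 | intermediate
22 | disiloxane-tethered (E)-enone/(E,E)-boryl diene | CC(C)=CCc1c(OCOC)ccc(C(=O)/C=C/c2cc3cc(-c4cc(OCOC)cc(OCOC)c4)oc3cc2O[Si](C(C)C)(C(C)C)O[Si](C(C)C)(C(C)C)Oc2cc(OCOC)ccc2/C=C/C(C)=C/B2OC(C)(C)C(C)(C)O2)c1O | intermediate
23 | VANOL spiroborate chelate of the tethered precursor (single axial configuration in the binaphthyl unit) | CC(C)=CCc1c(OCOC)ccc2c1O[B-]3(Oc4c(c(-c5ccccc5)cc5ccccc45)-c4c(O3)c5ccccc5cc4-c4ccccc4)[O+]=C2/C=C/c2cc3cc(-c4cc(OCOC)cc(OCOC)c4)oc3cc2O[Si](C(C)C)(C(C)C)O[Si](C(C)C)(C(C)C)Oc2cc(OCOC)ccc2/C=C/C(C)=C/B2OC(C)(C)C(C)(C)O2 | intermediate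
24 | VANOL spiroborate chelate of the cycloadduct (single axial configuration in the binaphthyl unit) | CC(C)=CCc1c(OCOC)ccc2c1O[B-]3(Oc4c(c(-c5ccccc5)cc5ccccc45)-c4c(O3)c5ccccc5cc4-c4ccccc4)[O+]=C2[C@@H]2[C@@H](c3ccc(OCOC)cc3O[Si](C(C)C)(C(C)C)O[Si](C(C)C)(C(C)C)O6)C=C(C)[C@@H](B3OC(C)(C)C(C)(C)O3)[C@H]2c2cc3cc(-c4cc(OCOC)cc(OCOC)c4)oc3cc26 | intermediate
25 | tethered exo cycloadduct, (2S,3R,4S,5S), C1=C6 alkene, Bpin on C2; C2–B, C3–aryl and C5–aryl on one face, C4–aroyl on the other | CC(C)=CCc1c(OCOC)ccc(C(=O)[C@@H]2[C@@H](c3ccc(OCOC)cc3O[Si](C(C)C)(C(C)C)O[Si](C(C)C)(C(C)C)O6)C=C(C)[C@@H](B3OC(C)(C)C(C)(C)O3)[C@H]2c2cc3cc(-c4cc(OCOC)cc(OCOC)c4)oc3cc26)c1O | intermediate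
26 | (3R,4R,5S) tetrakis-MOM ether of the target, C1=C2 alkene | CC(C)=CCc1c(OCOC)ccc(C(=O)[C@@H]2[C@@H](c3ccc(OCOC)cc3O)CC(C)=C[C@H]2c2cc3cc(-c4cc(OCOC)cc(OCOC)c4)oc3cc2O)c1O | intermediate
27 | CNP0150120.1, (3R,4R,5S) | CC(C)=CCc1c(O)ccc(C(=O)[C@@H]2[C@@H](c3ccc(O)cc3O)CC(C)=C[C@H]2c2cc3cc(-c4cc(O)cc(O)c4)oc3cc2O)c1O | target

**Totals**
- Total step count: 19.
- Longest linear sequence: 10 steps (7 → 14 → 15 → 16 → 17 → 18 → 19 → 22 → 25 → 26 → 27). The enone branch 4 → 5 → 6 → 10 → 11 → 12 → 13 → 22 is of equal length.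

**Steps most likely to fail**

1. Step 17.
- What may go wrong: the cycloaddition may be sluggish because C2–C3 joins two hindered carbons. The flexible twelve-membered bridge may also admit the acyl-endo folding, giving poor exo/endo selectivity. Facial selectivity may be poor, and oligomerisation may compete.
- Fallback (known chemistry; sets out from 14, 3 and 11 and returns at 26): the cyclohexene is made by the established intermolecular chiral-boron-promoted Diels–Alder reaction of a 2'-hydroxychalcone (C4=C5) with a dehydroprenyl arene (C3=C2–C1=C6), which gives the C1=C2 alkene directly. Allylation of 14 (allyl bromide, K2CO3, DMF) gives 2-(allyloxy)-4-(methoxymethoxy)benzaldehyde F1. Claisen–Schmidt condensation of this aldehyde with 3 (KOH, EtOH) gives (E)-3-[2-(allyloxy)-4-(methoxymethoxy)phenyl]-1-[2-hydroxy-4-(methoxymethoxy)-3-prenylphenyl]prop-2-en-1-one F2. Condensation of 11 with acetone (aq NaOH) gives (E)-4-{6-(allyloxy)-2-[3,5-bis(methoxymethoxy)phenyl]-1-benzofuran-5-yl}but-3-en-2-one F3. Wittig methylenation (Ph3P=CH2, THF) then gives 6-(allyloxy)-2-[3,5-bis(methoxymethoxy)phenyl]-5-[(E)-3-methylbuta-1,3-dien-1-yl]-1-benzofuran F4. The chalcone and the diene are combined under the VANOL–boron promoter, using the antipode that gives the (3R,4R,5S) adduct, chosen separately from that of step 17 because the new bond at C4 now goes to C3 and therefore forms on the other face of the chelated enone. The all-trans (3R,4R,5S) bis(allyl) tetrakis(MOM) exo adduct F5 is separated from its endo isomer by chromatography, and Pd(PPh3)4/morpholine removes both allyl groups to give 26.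

2. Step 18.
- What may go wrong: protonation may compete at the α-carbon C2, which leaves the alkene at C1=C6. Deboronation may also stay incomplete after the tether has already been lost.
- Fallback (sets out from 25 and returns at 26): oxidation of the C–B bond with retention (NaBO3·4H2O, THF/H2O) gives the tethered C2 allylic alcohol F6. Mitsunobu displacement with 2-nitrobenzenesulfonylhydrazide (PPh3, DEAD, THF, −30 °C → rt) with in situ sigmatropic loss of dinitrogen (Myers reductive allylic transposition) delivers hydrogen to C6 and gives the tethered C1=C2 cyclohexene F7. TBAF (THF, 0 °C) then removes the disiloxane to give 26.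

3. Step 14.
- What may go wrong: the alkenylcopper may be protonated instead of methylated. Borylcupration may occur at the styrenyl alkene or in a 1,4-sense across the enyne. The TIPS group may be lost, followed by O-methylation.
- Fallback (sets out from 17 and returns at 18): Negishi zirconium-catalysed methylalumination (Me3Al, Cp2ZrCl2, CH2Cl2, 0 °C) followed by I2 gives {2-[(1E,3E)-4-iodo-3-methylbuta-1,3-dien-1-yl]-5-(methoxymethoxy)phenoxy}triisopropylsilane F8. Miyaura borylation (B2pin2, PdCl2(dppf), KOAc, dioxane) converts it to 18 with retention of geometry.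

**Further compounds**
F1 | step 17 | 2-(allyloxy)-4-(methoxymethoxy)benzaldehyde | C=CCOc1cc(OCOC)ccc1C=O
F2 | step 17 | (E)-3-[2-(allyloxy)-4-(methoxymethoxy)phenyl]-1-[2-hydroxy-4-(methoxymethoxy)-3-prenylphenyl]prop-2-en-1-one | CC(C)=CCc1c(OCOC)ccc(C(=O)/C=C/c2ccc(OCOC)cc2OCC=C)c1O
F3 | step 17 | (E)-4-{6-(allyloxy)-2-[3,5-bis(methoxymethoxy)phenyl]-1-benzofuran-5-yl}but-3-en-2-one | CC(=O)/C=C/c1cc2cc(-c3cc(OCOC)cc(OCOC)c3)oc2cc1OCC=C
F4 | step 17 | 6-(allyloxy)-2-[3,5-bis(methoxymethoxy)phenyl]-5-[(E)-3-methylbuta-1,3-dien-1-yl]-1-benzofuran | C=C(C)/C=C/c1cc2cc(-c3cc(OCOC)cc(OCOC)c3)oc2cc1OCC=C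
F5 | step 17 | all-trans (3R,4R,5S) bis(allyl) tetrakis(MOM) exo adduct | CC(C)=CCc1c(OCOC)ccc(C(=O)[C@@H]2[C@@H](c3ccc(OCOC)cc3OCC=C)CC(C)=C[C@H]2c2cc3cc(-c4cc(OCOC)cc(OCOC)c4)oc3cc2OCC=C)c1O
F6 | step 18 | tethered C2 allylic alcohol (OH on the face of the C3 aryl, C1=C6 alkene) | CC(C)=CCc1c(OCOC)ccc(C(=O)[C@@H]2[C@@H](c3ccc(OCOC)cc3O[Si](C(C)C)(C(C)C)O[Si](C(C)C)(C(C)C)O6)C=C(C)[C@@H](O)[C@H]2c2cc3cc(-c4cc(OCOC)cc(OCOC)c4)oc3cc26)c1O
F7 | step 18 | tethered C1=C2 cyclohexene | CC(C)=CCc1c(OCOC)ccc(C(=O)[C@@H]2[C@@H](c3ccc(OCOC)cc3O[Si](C(C)C)(C(C)C)O[Si](C(C)C)(C(C)C)O6)CC(C)=C[C@H]2c2cc3cc(-c4cc(OCOC)cc(OCOC)c4)oc3cc26)c1O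
F8 | step 14 | {2-[(1E,3E)-4-iodo-3-methylbuta-1,3-dien-1-yl]-5-(methoxymethoxy)phenoxy}triisopropylsilane | COCOc1ccc(/C=C/C(C)=C/I)c(O[Si](C(C)C)(C(C)C)C(C)C)c1
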